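## Retrosynthetic overview

1. Target 46 comes from E,Z-diene diester 45 by a last-step epoxidation of C1=C10; 45 comes from macrocyclic alcohol 36 by two esterifications, with acid 38 (asymmetric hydrogenation of tiglic acid) at C3 and acid 43 (Sharpless epoxidation of tiglyl alcohol) at C8.
2. The ten-membered ring is closed at C3–C4 by intramolecular Nozaki–Hiyama–Kishi coupling of aldehyde/(Z)-vinyl iodide 33; C3 is then fixed by oxidation and CBS reduction.
3. The α-methylene-γ-lactone comes from 1,4-diol 26 (oxidative lactonisation, Eschenmoser methylenation); the (Z)-vinyl iodide comes from a propargylic alcohol whose C6 centre is set by Noyori transfer hydrogenation of ynone 15.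
4. E-C1=C10 comes from terminal alkyne 18 (Negishi carboalumination, oxirane opening); C7 from Fráter–Seebach allylation of β-hydroxy ester 5; C8 from ketoreductase reduction of achiral keto ester 1.
5. Ring order: γ-lactone (step 17), then the ten-membered carbocycle (step 22), then the oxirane (step 31).

Assumption: locants C1–C15 and the CIP descriptors quoted for compounds 17–46 follow germacrane numbering of the target (C6 = lactone O–CH, C7 = ring-fusion CH, C11–C13 = α-methylene lactone carbons, C14/C15 = methyls on C10/C4); the SMILES strings are authoritative.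

## Route

Step 1
Reactants: 1 ethyl 4-chloro-3-oxobutanoate
Product: 2 ethyl (3S)-4-chloro-3-hydroxybutanoate
Conditions: (S)-selective ketoreductase (KRED, NADPH-dependent carbonyl reductase), NADP+ (cat.), iPrOH, phosphate buffer pH 7/butyl acetate, 30 °C
Reagents that add atoms: none
Why: Enzymatic asymmetric carbonyl reduction, in which the ketoreductase delivers hydride from NADPH to one face of the prochiral β-keto ester and so sets C8 (the first stereocentre) as in the established biocatalytic reduction of this substrate.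

Step 2
Reactants: 2 ethyl (3S)-4-chloro-3-hydroxybutanoate
Product: 3 ethyl 2-[(2S)-oxiran-2-yl]acetate
Conditions: Ag2O (1.5 equiv), 4 Å MS, 1,2-dimethoxyethane, 60 °C, dark
Reagents that add atoms: none
Why: Silver-assisted intramolecular Williamson closure of the chlorohydrin under non-basic conditions avoids β-elimination to the crotonate, and the C–O bond at the stereocentre is untouched.

Step 3
Reactants: 3 ethyl 2-[(2S)-oxiran-2-yl]acetate; 4 ethynyltrimethylsilane
Product: 5 ethyl (3R)-3-hydroxy-6-(trimethylsilyl)hex-5-ynoate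
Conditions: 4, n-BuLi, THF, −78 °C; BF3·OEt2; then 3, −78 °C
Reagents that add atoms: none
Why: Yamaguchi BF3-promoted opening of the terminal epoxide by the lithium acetylide at the unsubstituted carbon, which the ester survives at −78 °C, leaves the carbinol centre unchanged (the descriptor changes by priority only).

Step 4
Reactants: 5 ethyl (3R)-3-hydroxy-6-(trimethylsilyl)hex-5-ynoate; 6 allyl bromide
Product: 7 ethyl (2R,3R)-3-hydroxy-2-(prop-2-en-1-yl)-6-(trimethylsilyl)hex-5-ynoate
Conditions: LiN(iPr)2 (2.2 equiv), THF, −78 → −20 °C; 6, DMPU, −78 → −10 °C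
Reagents that add atoms: none
Why: Fráter–Seebach alkylation, in which the chelated lithium alkoxide–enolate dianion is allylated on the face anti to the C8 substituent and sets C7 with the 2,3-anti relationship of the target.

Step 5
Reactants: 7 ethyl (2R,3R)-3-hydroxy-2-(prop-2-en-1-yl)-6-(trimethylsilyl)hex-5-ynoate
Product: 8 ethyl (2R,3R)-3-(tert-butyldimethylsilyloxy)-2-(prop-2-en-1-yl)-6-(trimethylsilyl)hex-5-ynoate
Conditions: TBSOTf, 2,6-lutidine, CH2Cl2, −78 → 0 °C
Reagents that add atoms: tert-butyldimethylsilyl trifluoromethanesulfonate, CC(C)(C)[Si](C)(C)OS(=O)(=O)C(F)(F)F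
Why: Standard silylation of a hindered secondary alcohol with a silyl triflate protects C8–OH until step 27.

Step 6
Reactants: 8 ethyl (2R,3R)-3-(tert-butyldimethylsilyloxy)-2-(prop-2-en-1-yl)-6-(trimethylsilyl)hex-5-ynoate
Product: 11 (3R)-3-[(1R)-1-(tert-butyldimethylsilyloxy)-4-(trimethylsilyl)but-3-yn-1-yl]oxolan-2-one, via aldehyde 9 (not isolated), via hydroxy ester 10 (not isolated)
Conditions: O3, CH2Cl2/MeOH, −78 °C; NaBH4, −78 → 0 °C; PPTS (cat.), CH2Cl2, rt
Reagents that add atoms: ozone, [O-][O+]=O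
Why: Ozonolysis cleaves the terminal alkene much faster than the silyl alkyne, and reductive work-up followed by acid-catalysed lactonisation onto the ethyl ester differentiates C12 (alcohol level) from C6 (acyl level) without touching a stereocentre.

Step 7
Reactants: 11 (3R)-3-[(1R)-1-(tert-butyldimethylsilyloxy)-4-(trimethylsilyl)but-3-yn-1-yl]oxolan-2-one
Product: 12 (2R,3R)-3-(tert-butyldimethylsilyloxy)-2-(2-hydroxyethyl)-N-methoxy-N-methyl-6-(trimethylsilyl)hex-5-ynamide
Conditions: MeNH(OMe)·HCl, AlMe3, CH2Cl2, 0 °C → rt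
Reagents that add atoms: N,O-dimethylhydroxylamine hydrochloride, CNOC.Cl
Why: Weinreb aminolysis of the lactone by the dimethylaluminium amide opens the ring, freeing the C12 hydroxyl and activating C6 for a single organometallic addition.

Step 8
Reactants: 12 hydroxy Weinreb amide
Product: 13 (2R,3R)-3-(tert-butyldimethylsilyloxy)-N-methoxy-N-methyl-2-[2-(triethylsilyloxy)ethyl]-6-(trimethylsilyl)hex-5-ynamide
Conditions: Et3SiCl, imidazole, CH2Cl2, 0 °C
Reagents that add atoms: chlorotriethylsilane, CC[Si](Cl)(CC)CC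
Why: Immediate silylation of the primary alcohol prevents re-lactonisation and gives a labile ether that can later be removed beside the tert-butyldimethylsilyl ethers.

Step 9
Reactants: 13 Weinreb amide; 14 prop-1-yn-1-ylmagnesium bromide
Product: 15 (5R,6R)-6-(tert-butyldimethylsilyloxy)-5-[2-(triethylsilyloxy)ethyl]-9-(trimethylsilyl)nona-2,8-diyn-4-one
Conditions: 14 (1.5 equiv), THF, −20 → 0 °C
Reagents that add atoms: none
Why: Weinreb ketone synthesis, in which the chelated tetrahedral intermediate stops at mono-addition and the adjacent C7 centre is not epimerised, brings in C4, C5 and C15.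

Step 10
Reactants: 15 ynone
Product: 16 (4S,5S,6R)-6-(tert-butyldimethylsilyloxy)-5-[2-(triethylsilyloxy)ethyl]-9-(trimethylsilyl)nona-2,8-diyn-4-ol
Conditions: Ru[(S,S)-TsDPEN](p-cymene) (3 mol %), iPrOH, rt
Reagents that add atoms: none
Why: Noyori asymmetric transfer hydrogenation of an alkynyl ketone, where the (S,S)-catalyst places the alkyne in its preferred quadrant and gives the (S)-propargylic alcohol (C6 of the target) under catalyst control.

Step 11
Reactants: 16 propargylic alcohol
Product: 17 triethylsilyl ether of 16 at the carbinol (C6–OSiEt3, C12–OSiEt3, C8–OTBS; 6S,7R,8R)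
Conditions: Et3SiOTf, 2,6-lutidine, CH2Cl2, −78 °C
Reagents that add atoms: triethylsilyl trifluoromethanesulfonate, CC[Si](CC)(CC)OS(=O)(=O)C(F)(F)F
Why: Silylation masks the propargylic hydroxyl so that it cannot direct or consume the organoaluminium reagents of step 13.

Step 12
Reactants: 17 bis-triethylsilyl ether
Product: 18 terminal alkyne (17 with H–C1≡C10 in place of Me3Si–C1≡C10; 6S,7R,8R)
Conditions: K2CO3 (0.2 equiv), MeOH, 0 °C
Reagents that add atoms: none
Why: Base-catalysed methanolysis cleaves the C(sp)–Si bond selectively while the O-silyl ethers survive the short, cold exposure.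

Step 13
Reactants: 18 terminal alkyne; 19 oxirane
Product: 22 (1(10)E)-homoallylic alcohol with free C3–OH (6S,7R,8R), via alkenylalane 20 (not isolated), via lithium alanate 21 (not isolated)
Conditions: AlMe3 (2.5 equiv), Cp2ZrCl2 (0.25 equiv), ClCH2CH2Cl, rt; volatiles removed; THF, n-BuLi, −78 °C; 19, −78 → 0 °C
Reagents that add atoms: trimethylaluminium, C[Al](C)C
Why: Negishi zirconium-catalysed carboalumination adds Me–Al syn across the terminal alkyne only (the internal alkyne is far slower), and opening of oxirane by the derived alanate with retention gives the E-trisubstituted C1=C10 alkene with C14, C2 and C3 in place.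

Step 14
Reactants: 22 homoallylic alcohol
Product: 23 C3–O-tert-butyldimethylsilyl ether of 22 (6S,7R,8R)
Conditions: TBSCl, imidazole, DMF, 0 °C → rt
Reagents that add atoms: tert-butyl(chloro)dimethylsilane, CC(C)(C)[Si](C)(C)Cl
Why: Routine silylation of the primary alcohol keeps C3 masked through the oxidation and enolate steps.

Step 15
Reactants: 23 tetrasilyl ether
Product: 24 diol with C6–OH and C12–OH free (C3–OTBS and C8–OTBS kept; 6S,7S,8R)
Conditions: PPTS (0.2 equiv), MeOH/CH2Cl2, 0 °C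
Reagents that add atoms: none
Why: Acid-catalysed methanolysis removes triethylsilyl ethers far faster than tert-butyldimethylsilyl ethers, so both Et3Si groups are cleaved selectively.

Step 16
Reactants: 24 propargylic diol
Product: 26 (4Z)-vinyl iodide diol (6S,7S,8R), via alkenylaluminate 25 (not isolated)
Conditions: NaAlH2(OCH2CH2OMe)2 (Red-Al, 4 equiv), THF, 0 °C → rt; EtOAc; I2, −78 → 0 °C
Reagents that add atoms: iodine, II
Why: Hydroxyl-directed trans-hydroalumination of the propargylic alcohol puts aluminium on C4 in a five-membered aluminate, and iodinolysis with retention gives the (Z)-vinyl iodide in which iodine is cis to C6.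

Step 17
Reactants: 26 (4Z)-vinyl iodide diol
Product: 28 trans-γ-lactone (6S,7S,8R), via lactol 27 (not isolated)
Conditions: TEMPO (0.2 equiv), PhI(OAc)2 (2.5 equiv), CH2Cl2, rt
Reagents that add atoms: none
Why: TEMPO/PhI(OAc)2 oxidises the primary alcohol selectively, the aldehyde is trapped by the C6 hydroxyl as a lactol, and this is oxidised on to the γ-lactone (first ring).

Step 18
Reactants: 28 trans-γ-lactone
Product: 29 11-(dimethylaminomethyl) lactone (6S,7S,8R,11R)
Conditions: LiN(iPr)2, THF, −78 °C; CH2=NMe2+ I−, −78 °C → rt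
Reagents that add atoms: dimethyl(methylidene)ammonium iodide (Eschenmoser's salt), C=[N+](C)C.[I-]
Why: Mannich reaction of the lactone lithium enolate with Eschenmoser's salt occurs anti to the C7 substituent and introduces C13 (the new centre is lost in step 19).

Step 19
Reactants: 29 Mannich base
Product: 31 α-methylene lactone (6S,7S,8R), via ammonium iodide 30 (not isolated)
Conditions: MeI, MeOH/CH2Cl2, rt; NaHCO3 (aq), EtOAc, rt
Reagents that add atoms: none
Why: Quaternisation of the amine followed by mild base-induced E1cB elimination of trimethylamine gives the exocyclic C11=C13 alkene.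

Step 20
Reactants: 31 α-methylene lactone
Product: 32 primary alcohol (31 with C3–OH free; 6S,7S,8R)
Conditions: HF·pyridine, pyridine, THF, 0 °C
Reagents that add atoms: none
Why: Buffered HF·pyridine cleaves the unhindered primary silyl ether much faster than the hindered secondary C8 ether.

Step 21
Reactants: 32 primary alcohol
Product: 33 aldehyde (C3 = CHO; 6S,7S,8R)
Conditions: Dess–Martin periodinane, NaHCO3, CH2Cl2, 0 °C
Reagents that add atoms: none
Why: Buffered Dess–Martin oxidation gives the β,γ-unsaturated aldehyde without migration of C1=C10 into conjugation, and the crude aldehyde is used at once.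

Step 22
Reactants: 33 aldehyde
Product: 34 (1(10)E,4Z)-3-hydroxy-8-(tert-butyldimethylsilyloxy)germacra-1(10),4,11(13)-trien-6,12-olide (6R,7S,8R; C3 epimers)
Conditions: CrCl2 (10 equiv), NiCl2 (0.1 equiv), DMSO/THF, 0.002 M, syringe pump, rt
Reagents that add atoms: none
Why: Intramolecular Nozaki–Hiyama–Kishi coupling, in which nickel-catalysed activation of the vinyl iodide gives an alkenylchromium species (trivalent chromium) with retained Z geometry that adds to the aldehyde at high dilution, forms C3–C4 and the ten-membered ring while lactone, enoate and silyl ether are inert.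

Step 23
Reactants: 34 macrocyclic allylic alcohol
Product: 35 (1(10)E,4Z)-8-(tert-butyldimethylsilyloxy)-3-oxogermacra-1(10),4,11(13)-trien-6,12-olide (6R,7S,8R)
Conditions: Dess–Martin periodinane, NaHCO3, CH2Cl2, 0 °C
Reagents that add atoms: none
Why: Oxidation of both C3 epimers to one Z-enone under neutral conditions converges the mixture.

Step 24
Reactants: 35 enone
Product: 36 (3S,6R,7S,8R)-3-hydroxy-8-(tert-butyldimethylsilyloxy)germacra-1(10)E,4Z,11(13)-trien-6,12-olide
Conditions: (R)-2-methyl-CBS-oxazaborolidine (0.3 equiv), catecholborane, toluene, −78 °C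
Reagents that add atoms: none
Why: Corey–Bakshi–Shibata reduction, in which the (R)-oxazaborolidine treats the α-methylalkenyl side as the large group and delivers hydride to give the (3S)-allylic alcohol by 1,2-reduction only.

Step 25
Reactants: 37 tiglic acid
Product: 38 (2R)-2-methylbutanoic acid
Conditions: H2 (4 atm), Ru(OAc)2[(R)-H8-BINAP] (0.5 mol %), MeOH, rt
Reagents that add atoms: none
Why: Noyori-type asymmetric hydrogenation of an α,β-unsaturated carboxylic acid, in which the carboxylate-bound (R)-bisphosphine ruthenium catalyst gives the (R)-acid.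

Step 26
Reactants: 36 (3S)-allylic alcohol; 38 (2R)-2-methylbutanoic acid
Product: 39 3-O-[(2R)-2-methylbutanoyl] ester of 36 (3S,6R,7S,8R)
Conditions: EDC·HCl, DMAP, CH2Cl2, 0 °C → rt
Reagents that add atoms: none
Why: Steglich esterification acylates the only free hydroxyl with retention at C3 and without racemising the simple α-methyl acid.

Step 27
Reactants: 39 C3 ester
Product: 40 (3S,6R,7R,8R)-8-hydroxy-3-[(2R)-2-methylbutanoyloxy]germacra-1(10)E,4Z,11(13)-trien-6,12-olide
Conditions: HF·pyridine, THF, 0 °C → rt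
Reagents that add atoms: none
Why: Mildly acidic fluoride desilylation frees C8–OH without base-mediated addition to the α-methylene lactone or ester migration.

Step 28
Reactants: 41 (E)-2-methylbut-2-en-1-ol
Product: 42 [(2S,3S)-2,3-dimethyloxiran-2-yl]methanol
Conditions: t-BuOOH, Ti(OiPr)4 (10 mol %), L-(+)-diethyl tartrate (12 mol %), 4 Å MS, CH2Cl2, −20 °C
Reagents that add atoms: tert-butyl hydroperoxide, CC(C)(C)OO
Why: Katsuki–Sharpless asymmetric epoxidation of the E-allylic alcohol, where the L-(+)-tartrate titanium catalyst delivers oxygen to the face that gives the (2S,3S)-epoxy alcohol.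

Step 29
Reactants: 42 epoxy alcohol
Product: 43 (2R,3S)-2,3-dimethyloxirane-2-carboxylic acid
Conditions: RuCl3·xH2O (2 mol %), NaIO4, CCl4/MeCN/H2O, rt
Reagents that add atoms: water, O
Why: Sharpless RuO4 oxidation takes the primary alcohol to the acid via the aldehyde hydrate and leaves the oxirane intact (the C2 descriptor changes by priority only).

Step 30
Reactants: 40 C8 alcohol; 43 (2R,3S)-2,3-dimethyloxirane-2-carboxylic acid
Product: 45 diester diene (3S,6R,7R,8R), via mixed anhydride 44 (not isolated)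
Conditions: 2,4,6-trichlorobenzoyl chloride, Et3N, THF, rt; then 40, DMAP, toluene, rt
Reagents that add atoms: none
Why: Yamaguchi esterification, in which DMAP attacks the less hindered carbonyl of the mixed anhydride, acylates the hindered C8 hydroxyl under non-acidic conditions that the glycidic acid tolerates.

Step 31
Reactants: 45 diester diene
Product: 46 (1R,3S,4Z,6R,7R,8R,10R)-1,10-epoxy-8-[(2R,3S)-2,3-dimethyloxirane-2-carbonyloxy]-3-[(2R)-2-methylbutanoyloxy]germacra-4,11(13)-dien-6,12-olide (CNP0265335.3)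
Conditions: mCPBA, NaHCO3, CH2Cl2, 0 °C
Reagents that add atoms: 3-chloroperoxybenzoic acid, OOC(=O)c1cccc(Cl)c1
Why: Prilezhaev epoxidation attacks only the electron-rich isolated C1=C10 alkene (C4=C5 is deactivated by two allylic acyloxy groups and C11=C13 is electron-poor), and syn delivery to the exposed outer face of the E-alkene gives the trans-1,10-epoxide.

## Compound list

1 | ethyl 4-chloro-3-oxobutanoate | CCOC(=O)CC(=O)CCl | starting material
2 | ethyl (3S)-4-chloro-3-hydroxybutanoate | CCOC(=O)C[C@H](O)CCl | intermediate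
3 | ethyl 2-[(2S)-oxiran-2-yl]acetate | CCOC(=O)C[C@H]1CO1 | intermediate
4 | ethynyltrimethylsilane | C#C[Si](C)(C)C | starting material
5 | ethyl (3R)-3-hydroxy-6-(trimethylsilyl)hex-5-ynoate | CCOC(=O)C[C@H](O)CC#C[Si](C)(C)C | intermediate
6 | allyl bromide (3-bromoprop-1-ene) | C=CCBr | starting material
7 | ethyl (2R,3R)-3-hydroxy-2-(prop-2-en-1-yl)-6-(trimethylsilyl)hex-5-ynoate (anti) | CCOC(=O)[C@H](CC=C)[C@H](O)CC#C[Si](C)(C)C | intermediate
8 | ethyl (2R,3R)-3-(tert-butyldimethylsilyloxy)-2-(prop-2-en-1-yl)-6-(trimethylsilyl)hex-5-ynoate | CCOC(=O)[C@H](CC=C)[C@H](O[Si](C)(C)C(C)(C)C)CC#C[Si](C)(C)C | intermediate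
9 | ethyl (2R,3R)-3-(tert-butyldimethylsilyloxy)-2-(2-oxoethyl)-6-(trimethylsilyl)hex-5-ynoate | CCOC(=O)[C@H](CC=O)[C@H](O[Si](C)(C)C(C)(C)C)CC#C[Si](C)(C)C | intermediate (not isolated)
10 | ethyl (2R,3R)-3-(tert-butyldimethylsilyloxy)-2-(2-hydroxyethyl)-6-(trimethylsilyl)hex-5-ynoate | CCOC(=O)[C@H](CCO)[C@H](O[Si](C)(C)C(C)(C)C)CC#C[Si](C)(C)C | intermediate (not isolated)
11 | (3R)-3-[(1R)-1-(tert-butyldimethylsilyloxy)-4-(trimethylsilyl)but-3-yn-1-yl]oxolan-2-one | O=C1OCC[C@@H]1[C@H](O[Si](C)(C)C(C)(C)C)CC#C[Si](C)(C)C | intermediate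
12 | (2R,3R)-3-(tert-butyldimethylsilyloxy)-2-(2-hydroxyethyl)-N-methoxy-N-methyl-6-(trimethylsilyl)hex-5-ynamide | CON(C)C(=O)[C@H](CCO)[C@H](O[Si](C)(C)C(C)(C)C)CC#C[Si](C)(C)C | intermediate
13 | (2R,3R)-3-(tert-butyldimethylsilyloxy)-N-methoxy-N-methyl-2-[2-(triethylsilyloxy)ethyl]-6-(trimethylsilyl)hex-5-ynamide | CON(C)C(=O)[C@H](CCO[Si](CC)(CC)CC)[C@H](O[Si](C)(C)C(C)(C)C)CC#C[Si](C)(C)C | intermediate
14 | prop-1-yn-1-ylmagnesium bromide | CC#C[Mg]Br | starting material
15 | (5R,6R)-6-(tert-butyldimethylsilyloxy)-5-[2-(triethylsilyloxy)ethyl]-9-(trimethylsilyl)nona-2,8-diyn-4-one | CC#CC(=O)[C@H](CCO[Si](CC)(CC)CC)[C@H](O[Si](C)(C)C(C)(C)C)CC#C[Si](C)(C)C | intermediate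
16 | (4S,5S,6R)-6-(tert-butyldimethylsilyloxy)-5-[2-(triethylsilyloxy)ethyl]-9-(trimethylsilyl)nona-2,8-diyn-4-ol | CC#C[C@@H](O)[C@H](CCO[Si](CC)(CC)CC)[C@H](O[Si](C)(C)C(C)(C)C)CC#C[Si](C)(C)C | intermediate
17 | triethylsilyl ether of 16 at the carbinol (C6–OSiEt3, C12–OSiEt3, C8–OTBS, Me3Si–C1≡C10; 6S,7R,8R) | CC#C[C@@H](O[Si](CC)(CC)CC)[C@H](CCO[Si](CC)(CC)CC)[C@H](O[Si](C)(C)C(C)(C)C)CC#C[Si](C)(C)C | intermediate
18 | terminal alkyne, 17 with H–C1≡C10 (6S,7R,8R) | CC#C[C@@H](O[Si](CC)(CC)CC)[C@H](CCO[Si](CC)(CC)CC)[C@H](O[Si](C)(C)C(C)(C)C)CC#C | intermediate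
19 | oxirane (ethylene oxide) | C1CO1 | starting material
20 | (E)-alkenyl(dimethyl)alane, Me2Al–C1H=C10(CH3)–C9 with Al cis to the new methyl | CC#C[C@@H](O[Si](CC)(CC)CC)[C@H](CCO[Si](CC)(CC)CC)[C@H](O[Si](C)(C)C(C)(C)C)C/C(C)=C/[Al](C)C | intermediate (not isolated)
21 | lithium butyl(dimethyl)alkenylalanate from 20 | [Li+].CC#C[C@@H](O[Si](CC)(CC)CC)[C@H](CCO[Si](CC)(CC)CC)[C@H](O[Si](C)(C)C(C)(C)C)C/C(C)=C/[Al-](C)(C)CCCC | intermediate (not isolated)
22 | (1(10)E)-homoallylic alcohol, HO–C3H2–C2H2–C1H=C10(CH3)–C9H2–C8H(OTBS)–C7H(CH2CH2OSiEt3)–C6H(OSiEt3)–C5≡C4–CH3 (6S,7R,8R) | CC#C[C@@H](O[Si](CC)(CC)CC)[C@H](CCO[Si](CC)(CC)CC)[C@H](O[Si](C)(C)C(C)(C)C)C/C(C)=C/CCO | intermediate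
23 | C3–O-tert-butyldimethylsilyl ether of 22 (6S,7R,8R) | CC#C[C@@H](O[Si](CC)(CC)CC)[C@H](CCO[Si](CC)(CC)CC)[C@H](O[Si](C)(C)C(C)(C)C)C/C(C)=C/CCO[Si](C)(C)C(C)(C)C | intermediate
24 | diol, 23 without its two triethylsilyl groups (C6–OH, C12–OH; 6S,7S,8R) | CC#C[C@@H](O)[C@H](CCO)[C@H](O[Si](C)(C)C(C)(C)C)C/C(C)=C/CCO[Si](C)(C)C(C)(C)C | intermediate
25 | sodium cyclic alkenylaluminate (Al on C4 and O6, H on C5) | [Na+].COCCO[Al-]1(OCCOC)O[C@@H]([C@H](CCO)[C@H](O[Si](C)(C)C(C)(C)C)C/C(C)=C/CCO[Si](C)(C)C(C)(C)C)C=C1C | intermediate (not isolated)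
26 | (4Z)-vinyl iodide diol, I–C4(CH3)=C5H–C6H(OH) with C12–OH free (6S,7S,8R) | C/C(I)=C/[C@@H](O)[C@H](CCO)[C@H](O[Si](C)(C)C(C)(C)C)C/C(C)=C/CCO[Si](C)(C)C(C)(C)C | intermediate
27 | lactol (C12 hemiacetal with O6) | C/C(I)=C/[C@H]1OC(O)C[C@@H]1[C@H](O[Si](C)(C)C(C)(C)C)C/C(C)=C/CCO[Si](C)(C)C(C)(C)C | intermediate (not isolated)
28 | trans-γ-lactone (6,12-olide) with the (Z)-2-iodoprop-1-enyl group on C6 and the C8(OTBS)–C9–C10(CH3)=C1–C2–C3–OTBS chain on C7 (6S,7S,8R) | C/C(I)=C/[C@H]1OC(=O)C[C@@H]1[C@H](O[Si](C)(C)C(C)(C)C)C/C(C)=C/CCO[Si](C)(C)C(C)(C)C | intermediate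
29 | 11-(dimethylaminomethyl) lactone, aminomethyl trans to the C7 side chain (6S,7S,8R,11R) | C/C(I)=C/[C@H]1OC(=O)[C@@H](CN(C)C)[C@@H]1[C@H](O[Si](C)(C)C(C)(C)C)C/C(C)=C/CCO[Si](C)(C)C(C)(C)C | intermediate
30 | trimethylammonium iodide of 29 | C/C(I)=C/[C@H]1OC(=O)[C@@H](C[N+](C)(C)C)[C@@H]1[C@H](O[Si](C)(C)C(C)(C)C)C/C(C)=C/CCO[Si](C)(C)C(C)(C)C.[I-] | intermediate (not isolated)
31 | α-methylene lactone, C11=C13H2 (6S,7S,8R) | C/C(I)=C/[C@H]1OC(=O)C(=C)[C@@H]1[C@H](O[Si](C)(C)C(C)(C)C)C/C(C)=C/CCO[Si](C)(C)C(C)(C)C | intermediate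
32 | primary alcohol, 31 with C3–OH free (6S,7S,8R) | C/C(I)=C/[C@H]1OC(=O)C(=C)[C@@H]1[C@H](O[Si](C)(C)C(C)(C)C)C/C(C)=C/CCO | intermediate
33 | aldehyde, 32 with C3 = CHO (6S,7S,8R) | C/C(I)=C/[C@H]1OC(=O)C(=C)[C@@H]1[C@H](O[Si](C)(C)C(C)(C)C)C/C(C)=C/CC=O | intermediate
34 | (1(10)E,4Z)-3-hydroxy-8-(tert-butyldimethylsilyloxy)germacra-1(10),4,11(13)-trien-6,12-olide, C3 epimers (6R,7S,8R) | C=C1C(=O)O[C@@H]2/C=C(/C)C(O)C/C=C(\C)C[C@@H](O[Si](C)(C)C(C)(C)C)[C@@H]12 | intermediate
35 | (1(10)E,4Z)-8-(tert-butyldimethylsilyloxy)-3-oxogermacra-1(10),4,11(13)-trien-6,12-olide (6R,7S,8R) | C=C1C(=O)O[C@@H]2/C=C(/C)C(=O)C/C=C(\C)C[C@@H](O[Si](C)(C)C(C)(C)C)[C@@H]12 | intermediate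
36 | (3S,6R,7S,8R)-3-hydroxy-8-(tert-butyldimethylsilyloxy)germacra-1(10)E,4Z,11(13)-trien-6,12-olide | C=C1C(=O)O[C@@H]2/C=C(/C)[C@@H](O)C/C=C(\C)C[C@@H](O[Si](C)(C)C(C)(C)C)[C@@H]12 | intermediate
37 | tiglic acid, (E)-2-methylbut-2-enoic acid | C/C=C(\C)C(=O)O | starting material
38 | (2R)-2-methylbutanoic acid | CC[C@@H](C)C(=O)O | intermediate
39 | 3-O-[(2R)-2-methylbutanoyl] ester of 36 (3S,6R,7S,8R) | C=C1C(=O)O[C@@H]2/C=C(/C)[C@@H](OC(=O)[C@H](C)CC)C/C=C(\C)C[C@@H](O[Si](C)(C)C(C)(C)C)[C@@H]12 | intermediate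
40 | (3S,6R,7R,8R)-8-hydroxy-3-[(2R)-2-methylbutanoyloxy]germacra-1(10)E,4Z,11(13)-trien-6,12-olide | C=C1C(=O)O[C@@H]2/C=C(/C)[C@@H](OC(=O)[C@H](C)CC)C/C=C(\C)C[C@@H](O)[C@@H]12 | intermediate
41 | (E)-2-methylbut-2-en-1-ol (tiglyl alcohol) | C/C=C(\C)CO | starting material
42 | [(2S,3S)-2,3-dimethyloxiran-2-yl]methanol | OC[C@]1(C)O[C@H]1C | intermediate
43 | (2R,3S)-2,3-dimethyloxirane-2-carboxylic acid | OC(=O)[C@]1(C)O[C@H]1C | intermediate
44 | (2R,3S)-2,3-dimethyloxirane-2-carboxylic 2,4,6-trichlorobenzoic anhydride | O=C(OC(=O)c1c(Cl)cc(Cl)cc1Cl)[C@]1(C)O[C@H]1C | intermediate (not isolated)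
45 | (3S,6R,7R,8R)-8-[(2R,3S)-2,3-dimethyloxirane-2-carbonyloxy]-3-[(2R)-2-methylbutanoyloxy]germacra-1(10)E,4Z,11(13)-trien-6,12-olide | C=C1C(=O)O[C@@H]2/C=C(/C)[C@@H](OC(=O)[C@H](C)CC)C/C=C(\C)C[C@@H](OC(=O)[C@]3(C)O[C@H]3C)[C@@H]12 | intermediate
46 | (1R,3S,4Z,6R,7R,8R,10R)-1,10-epoxy-8-[(2R,3S)-2,3-dimethyloxirane-2-carbonyloxy]-3-[(2R)-2-methylbutanoyloxy]germacra-4,11(13)-dien-6,12-olide (CNP0265335.3) | C=C1C(=O)O[C@@H]2/C=C(/C)[C@@H](OC(=O)[C@H](C)CC)C[C@H]3O[C@]3(C)C[C@@H](OC(=O)[C@]3(C)O[C@H]3C)[C@@H]12 | target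

## Step count and risks

Total step count: 31 (28 on the main line, 1 for acid 38, 2 for acid 43).
Longest linear sequence: 28 steps (steps 1–24, 26, 27, 30 and 31, from 1 to 46).

Three steps most likely to fail:

Step 22, ring closure. Ring strain, oligomerisation or simple reduction of the iodide may keep the Nozaki–Hiyama–Kishi yield low. The fallback changes the ring-closing reaction to an intramolecular acyl–Stille coupling that makes the same C3–C4 bond at the ketone level. It sets out from alcohol 32. Hexamethylditin and Pd(PPh3)4 (toluene, 80 °C) exchange iodine for tin with retention and give the (Z)-trimethylstannyl alcohol F1. Dess–Martin oxidation followed by NaClO2/NaH2PO4/2-methylbut-2-ene gives the stannyl carboxylic acid F2. 1-Chloro-N,N,2-trimethylprop-1-en-1-amine converts it into the stannyl acid chloride F3, which is added by syringe pump to Pd2(dba)3/tri(2-furyl)phosphine in THF. The coupling gives enone 35, where the fallback comes back to the route; steps 21–23 are bypassed.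

Step 24, configuration at C3. The ring conformation may override the catalyst and give the 3R alcohol. The fallback accepts the substrate-controlled epimer and inverts it while the ester is made. It sets out from enone 35. Luche reduction (NaBH4, CeCl3·7H2O, MeOH, −78 °C) gives the (3R)-allylic alcohol F4. Mitsunobu esterification with acid 38 (PPh3, diisopropyl azodicarboxylate, toluene, 0 °C) goes with inversion and gives ester 39, where the route is rejoined.

Step 31, face selectivity of the epoxidation. The peracid may attack the other face of C1=C10 or give a mixture. The fallback is a two-step halohydrin sequence that puts the oxygen on the face opposite to the one an electrophile prefers. It sets out from diene 45. N-Bromosuccinimide in aqueous acetone (0 °C) forms the bromonium ion on the exposed face and water opens it anti at the tertiary C10, giving bromohydrin F5. Ag2O in 1,2-dimethoxyethane closes the oxirane by backside displacement of bromide at C1 and gives 46 directly.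

## Further compounds

F1 | step 22 | (Z)-trimethylstannyl alcohol (32 with SnMe3 in place of iodine) | C/C([Sn](C)(C)C)=C/[C@H]1OC(=O)C(=C)[C@@H]1[C@H](O[Si](C)(C)C(C)(C)C)C/C(C)=C/CCO
F2 | step 22 | stannyl carboxylic acid (C3 = CO2H) | C/C([Sn](C)(C)C)=C/[C@H]1OC(=O)C(=C)[C@@H]1[C@H](O[Si](C)(C)C(C)(C)C)C/C(C)=C/CC(=O)O
F3 | step 22 | stannyl acid chloride (C3 = COCl) | C/C([Sn](C)(C)C)=C/[C@H]1OC(=O)C(=C)[C@@H]1[C@H](O[Si](C)(C)C(C)(C)C)C/C(C)=C/CC(=O)Cl
F4 | step 24 | (3R)-allylic alcohol, C3 epimer of 36 | C=C1C(=O)O[C@@H]2/C=C(/C)[C@H](O)C/C=C(\C)C[C@@H](O[Si](C)(C)C(C)(C)C)[C@@H]12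
F5 | step 31 | bromohydrin of 45 (Br on C1, OH on C10, anti) | C=C1C(=O)O[C@@H]2/C=C(/C)[C@@H](OC(=O)[C@H](C)CC)C[C@H](Br)[C@](C)(O)C[C@@H](OC(=O)[C@]3(C)O[C@H]3C)[C@@H]12
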